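**Retrosynthetic overview**

1. The target is a (3R,4R)-trans-α,β-dibenzyl-γ-butyrolactone: the benzyl on C3 carries an open (1S,2S)-1,2-diarylpropane-1,3-diol unit, the benzyl on C4 a (2S,3R)-trans-2-aryl-3-hydroxymethyl-2,3-dihydrobenzofuran.
2. Enabling feature: in the lactone ring (O1–C2(=O)–C3–C4–C5) C3 is α and C4 is β to the carbonyl, each bears one benzylic CH2 and the two are trans, which is the retron of conjugate addition at C4 followed by enolate benzylation at C3; the CH2 on C3 sits on the central ring of the open unit, para to its phenol oxygen and between two unsubstituted ortho positions, so its bromide is an unhindered, activated electrophile.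
3. Key disconnection: C3–CH2 (benzyl bromide 18 + lithium enolate 32), the enolate being generated in the same flask by the C4–C disconnection (2-lithio-1,3-dithiane 31 + (5R)-5-menthyloxyfuranone 30); this three-component coupling assembles the whole carbon skeleton and both lactone stereocentres.
4. Both halves come from one arylacetic acid 6 (activated once as mixed anhydride 9) and aldehyde 8 by Evans Mg-catalysed anti-aldol reactions in the two enantiomeric auxiliary series: the (1S,2S)-diol stays open (fragment A, 18), the (1R,2R)-diol is cyclised (fragment B, 29).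
5. Ring order: dihydrobenzofuran ring (step 19), temporary 1,3-dithiane ring (step 23, removed in step 25); the lactone ring enters ready-made with 30 and is opened and re-closed in step 26, when the menthyloxy acetal carbon becomes C5H2; desilylation ends the route.

Key step: step 24

Abbreviations: TBS = tert-butyldimethylsilyl; G = 4-(TBS-oxy)-3-methoxyphenyl; Men = (1R,2S,5R)-2-isopropyl-5-methylcyclohexyl (l-menthyl); ArA = 4-(TBS-oxy)-3-[(1S,2S)-1,3-bis(TBS-oxy)-1-G-propan-2-yl]-5-methoxyphenyl; ArB = (2S,3R)-2-G-3-[(TBS-oxy)methyl]-7-methoxy-2,3-dihydrobenzofuran-5-yl.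

Assumption 1: (5R)-5-(l-menthyloxy)furan-2(5H)-one 30 is taken as a purchasable reagent (otherwise it is made from furfural by photo-oxygenation and acetalisation with l-menthol).

Assumption 2: the Mg-catalysed anti-aldol is taken to follow the chelated (Z)-enolate model (aldehyde anti to the 4-benzyl group of the auxiliary), so the (S)-auxiliary gives the (2R,3S) adduct; if the opposite anti adduct formed, the two auxiliaries would simply exchange roles.

**Common acid, activated acid and aldehyde**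

Step 1
Reactants: 1 methyl vanillate (methyl 4-hydroxy-3-methoxybenzoate)
Product: 2 methyl 4-(allyloxy)-3-methoxybenzoate
Conditions: allyl bromide, K2CO3, acetone, reflux
Reagents that add atoms: allyl bromide, C=CCBr
Why: Williamson O-allylation of the phenoxide installs the aryl allyl ether needed for the Claisen rearrangement.

Step 2
Reactants: 2 methyl 4-(allyloxy)-3-methoxybenzoate
Product: 3 methyl 3-allyl-4-hydroxy-5-methoxybenzoate
Conditions: N,N-diethylaniline, 200 °C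
Reagents that add atoms: none
Why: The aromatic Claisen rearrangement ([3,3]) delivers the allyl group to the only free ortho position (the other one carries OMe) and tautomerisation restores the phenol.

Step 3
Reactants: 3 methyl 3-allyl-4-hydroxy-5-methoxybenzoate
Product: 4 methyl 3-allyl-4-(benzyloxy)-5-methoxybenzoate
Conditions: BnBr, K2CO3, DMF, 60 °C
Reagents that add atoms: benzyl bromide, BrCc1ccccc1
Why: Williamson O-benzylation masks the phenol with a group that survives oxidation, enolisation and hydride steps and is later removed by hydrogenolysis.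

Step 4
Reactants: 4 methyl 3-allyl-4-(benzyloxy)-5-methoxybenzoate
Product: 5 methyl 4-(benzyloxy)-3-methoxy-5-(2-oxoethyl)benzoate
Conditions: OsO4 (2 mol %), NaIO4, 2,6-lutidine, dioxane/H2O, rt
Reagents that add atoms: sodium periodate (oxygen delivered through catalytic OsO4), [Na+].[O-]I(=O)(=O)=O
Why: Lemieux–Johnson oxidative cleavage of the terminal alkene gives the arylacetaldehyde, 2,6-lutidine suppressing over-oxidation, and the sensitive aldehyde is carried on crude.

Step 5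
Reactants: 5 methyl 4-(benzyloxy)-3-methoxy-5-(2-oxoethyl)benzoate
Product: 6 2-[2-(benzyloxy)-3-methoxy-5-(methoxycarbonyl)phenyl]acetic acid
Conditions: NaClO2, NaH2PO4, 2-methyl-2-butene, t-BuOH/H2O, 0 °C to rt
Reagents that add atoms: sodium chlorite, [Na+].[O-]Cl=O
Why: Pinnick oxidation converts the aldehyde into the acid under buffered conditions that leave the benzyl ether, the ester and the electron-rich ring alone.

Step 6
Reactants: 7 vanillin
Product: 8 4-(TBS-oxy)-3-methoxybenzaldehyde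
Conditions: TBSCl, imidazole, DMF, rt
Reagents that add atoms: tert-butyldimethylsilyl chloride, CC(C)(C)[Si](C)(C)Cl
Why: Silylation of the phenol gives a non-enolisable aryl aldehyde whose protecting group is base-stable at low temperature and falls to hydroxide or fluoride at the end.

Step 7
Reactants: 6 2-[2-(benzyloxy)-3-methoxy-5-(methoxycarbonyl)phenyl]acetic acid
Product: 9 mixed anhydride of acid 6 with pivalic acid, kept as a cold filtered THF solution and divided into two equal portions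
Conditions: PivCl, Et3N, THF, −20 °C; filtration under argon
Reagents that add atoms: pivaloyl chloride, CC(C)(C)C(=O)Cl
Why: Acylation of the triethylammonium carboxylate by pivaloyl chloride gives the mixed anhydride, in which the arylacetyl carbonyl is the unhindered electrophilic site; one batch is prepared and serves both auxiliary series (steps 8 and 15), each portion being used at once.

**Fragment A (open unit, benzyl bromide 18)**

Step 8
Reactants: 9 mixed anhydride of acid 6 with pivalic acid (first portion), 10 (S)-4-benzyloxazolidin-2-one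
Product: 11 (S)-4-benzyl-3-{[2-(benzyloxy)-3-methoxy-5-(methoxycarbonyl)phenyl]acetyl}oxazolidin-2-one
Conditions: LiCl, Et3N, THF, −20 °C to rt
Reagents that add atoms: none
Why: N-Acylation of the oxazolidinone by the mixed pivalic anhydride (LiCl/Et3N protocol) attaches the Evans auxiliary at the less hindered carbonyl without strong base, so the methyl ester is not touched.

Step 9
Reactants: 11 (S)-4-benzyl-3-{[2-(benzyloxy)-3-methoxy-5-(methoxycarbonyl)phenyl]acetyl}oxazolidin-2-one, 8 4-(TBS-oxy)-3-methoxybenzaldehyde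
Product: 13 (S)-4-benzyl-3-[(2R,3S)-2-[2-(benzyloxy)-3-methoxy-5-(methoxycarbonyl)phenyl]-3-hydroxy-3-G-propanoyl]oxazolidin-2-one, via O-trimethylsilyl aldol ether 12 (not isolated)
Conditions: MgCl2 (20 mol %), Et3N, TMSCl, EtOAc, rt; then 1 M HCl, THF, 0 °C
Reagents that add atoms: none
Why: Evans magnesium halide-catalysed direct anti-aldol reaction: soft enolisation gives the Mg-chelated (Z)-enolate, the aldehyde adds to the face opposite the auxiliary benzyl group through a boat transition state, which sets C2 (R) and C3 (S) in the anti relationship, and silylation of the aldolate drives turnover and blocks retro-aldol.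

Step 10
Reactants: 13 (S)-4-benzyl-3-[(2R,3S)-2-[2-(benzyloxy)-3-methoxy-5-(methoxycarbonyl)phenyl]-3-hydroxy-3-G-propanoyl]oxazolidin-2-one
Product: 14 methyl 4-(benzyloxy)-3-[(1S,2S)-1,3-dihydroxy-1-G-propan-2-yl]-5-methoxybenzoate
Conditions: LiBH4, MeOH, THF, 0 °C
Reagents that add atoms: none
Why: Reductive cleavage of the N-acyloxazolidinone by LiBH4 (the imide is far more electrophilic than the electron-rich methyl benzoate) releases the primary alcohol without touching either stereocentre and returns the auxiliary.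

Step 11
Reactants: 14 methyl 4-(benzyloxy)-3-[(1S,2S)-1,3-dihydroxy-1-G-propan-2-yl]-5-methoxybenzoate
Product: 15 methyl 4-hydroxy-3-[(1S,2S)-1,3-dihydroxy-1-G-propan-2-yl]-5-methoxybenzoate
Conditions: H2 (1 atm), Pd/C, EtOAc, rt
Reagents that add atoms: none
Why: Hydrogenolysis of the aryl benzyl ether over Pd/C in a neutral solvent is faster than cleavage of the secondary benzylic C–OH bond and leaves ester and silyl ether intact.

Step 12
Reactants: 15 methyl 4-hydroxy-3-[(1S,2S)-1,3-dihydroxy-1-G-propan-2-yl]-5-methoxybenzoate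
Product: 16 methyl 4-(TBS-oxy)-3-[(1S,2S)-1,3-bis(TBS-oxy)-1-G-propan-2-yl]-5-methoxybenzoate (ArA–CO2Me)
Conditions: TBSOTf, 2,6-lutidine, CH2Cl2, 0 °C to rt
Reagents that add atoms: tert-butyldimethylsilyl triflate, CC(C)(C)[Si](C)(C)OS(=O)(=O)C(F)(F)F
Why: Exhaustive silylation with the reactive silyl triflate protects the hindered phenol, the secondary benzylic alcohol and the primary alcohol in one operation, giving a fragment that carries only fluoride-labile groups.

Step 13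
Reactants: 16 methyl 4-(TBS-oxy)-3-[(1S,2S)-1,3-bis(TBS-oxy)-1-G-propan-2-yl]-5-methoxybenzoate
Product: 17 {4-(TBS-oxy)-3-[(1S,2S)-1,3-bis(TBS-oxy)-1-G-propan-2-yl]-5-methoxyphenyl}methanol (ArA–CH2OH)
Conditions: i-Bu2AlH, CH2Cl2, −78 °C; aq. potassium sodium tartrate
Reagents that add atoms: none
Why: i-Bu2AlH reduces the methyl benzoate to the benzylic alcohol at low temperature while aryl and alkyl silyl ethers are inert to the hydride.

Step 14
Reactants: 17 {4-(TBS-oxy)-3-[(1S,2S)-1,3-bis(TBS-oxy)-1-G-propan-2-yl]-5-methoxyphenyl}methanol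
Product: 18 4-(TBS-oxy)-3-[(1S,2S)-1,3-bis(TBS-oxy)-1-G-propan-2-yl]-5-methoxybenzyl bromide (ArA–CH2Br, fragment A)
Conditions: CBr4, PPh3, CH2Cl2, 0 °C
Reagents that add atoms: carbon tetrabromide, BrC(Br)(Br)Br
Why: The Appel reaction converts the primary benzylic alcohol into the bromide under neutral conditions that do not ionise the silyl ethers, and the activated bromide is used at once.

**Fragment B (phenylcoumaran dithiane 29)**

Step 15
Reactants: 9 mixed anhydride of acid 6 with pivalic acid (second portion), 19 (R)-4-benzyloxazolidin-2-one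
Product: 20 (R)-4-benzyl-3-{[2-(benzyloxy)-3-methoxy-5-(methoxycarbonyl)phenyl]acetyl}oxazolidin-2-one
Conditions: LiCl, Et3N, THF, −20 °C to rt
Reagents that add atoms: none
Why: The same mixed-anhydride N-acylation as in step 8 attaches the enantiomeric auxiliary for the mirror-image series.

Step 16
Reactants: 20 (R)-4-benzyl-3-{[2-(benzyloxy)-3-methoxy-5-(methoxycarbonyl)phenyl]acetyl}oxazolidin-2-one, 8 4-(TBS-oxy)-3-methoxybenzaldehyde
Product: 22 (R)-4-benzyl-3-[(2S,3R)-2-[2-(benzyloxy)-3-methoxy-5-(methoxycarbonyl)phenyl]-3-hydroxy-3-G-propanoyl]oxazolidin-2-one, via O-trimethylsilyl aldol ether 21 (not isolated)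
Conditions: MgCl2 (20 mol %), Et3N, TMSCl, EtOAc, rt; then 1 M HCl, THF, 0 °C
Reagents that add atoms: none
Why: Evans magnesium halide-catalysed anti-aldol reaction, mirror image of step 9, in which the (R)-auxiliary sets C2 (S), the centre that becomes C3 of the dihydrobenzofuran, and C3 (R).

Step 17
Reactants: 22 (R)-4-benzyl-3-[(2S,3R)-2-[2-(benzyloxy)-3-methoxy-5-(methoxycarbonyl)phenyl]-3-hydroxy-3-G-propanoyl]oxazolidin-2-one
Product: 23 methyl 4-(benzyloxy)-3-[(1R,2R)-1,3-dihydroxy-1-G-propan-2-yl]-5-methoxybenzoate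
Conditions: LiBH4, MeOH, THF, 0 °C
Reagents that add atoms: none
Why: Chemoselective reductive removal of the auxiliary by LiBH4, as in step 10, gives the 1,3-diol with both stereocentres intact.

Step 18
Reactants: 23 methyl 4-(benzyloxy)-3-[(1R,2R)-1,3-dihydroxy-1-G-propan-2-yl]-5-methoxybenzoate
Product: 24 methyl 4-hydroxy-3-[(1R,2R)-1,3-dihydroxy-1-G-propan-2-yl]-5-methoxybenzoate
Conditions: H2 (1 atm), Pd/C, EtOAc, rt
Reagents that add atoms: none
Why: Hydrogenolysis of the aryl benzyl ether frees the phenol that will become the ring oxygen, the benzylic alcohol surviving under neutral conditions.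

Step 19
Reactants: 24 methyl 4-hydroxy-3-[(1R,2R)-1,3-dihydroxy-1-G-propan-2-yl]-5-methoxybenzoate
Product: 25 methyl (2S,3R)-2-G-3-(hydroxymethyl)-7-methoxy-2,3-dihydrobenzofuran-5-carboxylate
Conditions: TsOH·H2O (10 mol %), CH2Cl2, 0 °C to rt
Reagents that add atoms: none
Why: Acid-promoted cyclodehydration through the 4-silyloxy-3-methoxybenzyl cation lets the phenol close the five-membered ring at the benzylic carbon only (the primary alcohol cannot ionise), and the favoured trans arrangement of aryl and CH2OH gives C2 (S) whatever the carbinol configuration, with C3 (R) carried over from the aldol.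

Step 20
Reactants: 25 methyl (2S,3R)-2-G-3-(hydroxymethyl)-7-methoxy-2,3-dihydrobenzofuran-5-carboxylate
Product: 26 methyl (2S,3R)-2-G-3-[(TBS-oxy)methyl]-7-methoxy-2,3-dihydrobenzofuran-5-carboxylate (ArB–CO2Me)
Conditions: TBSCl, imidazole, DMF, rt
Reagents that add atoms: tert-butyldimethylsilyl chloride, CC(C)(C)[Si](C)(C)Cl
Why: Silylation of the primary alcohol removes the last acidic proton before the organolithium step.

Step 21
Reactants: 26 methyl (2S,3R)-2-G-3-[(TBS-oxy)methyl]-7-methoxy-2,3-dihydrobenzofuran-5-carboxylate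
Product: 27 {(2S,3R)-2-G-3-[(TBS-oxy)methyl]-7-methoxy-2,3-dihydrobenzofuran-5-yl}methanol (ArB–CH2OH)
Conditions: i-Bu2AlH, CH2Cl2, −78 °C; aq. potassium sodium tartrate
Reagents that add atoms: none
Why: Hydride reduction of the aryl ester to the benzylic alcohol, as in step 13, spares the silyl ethers and the benzylic ether of the heterocycle.

Step 22
Reactants: 27 {(2S,3R)-2-G-3-[(TBS-oxy)methyl]-7-methoxy-2,3-dihydrobenzofuran-5-yl}methanol
Product: 28 (2S,3R)-2-G-3-[(TBS-oxy)methyl]-7-methoxy-2,3-dihydrobenzofuran-5-carbaldehyde (ArB–CHO)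
Conditions: MnO2, CH2Cl2, rt
Reagents that add atoms: none
Why: MnO2 oxidises the electron-rich benzylic alcohol selectively to the aldehyde without over-oxidation.

Step 23
Reactants: 28 (2S,3R)-2-G-3-[(TBS-oxy)methyl]-7-methoxy-2,3-dihydrobenzofuran-5-carbaldehyde
Product: 29 2-(ArB)-1,3-dithiane (fragment B)
Conditions: HS(CH2)3SH, Zn(OTf)2 (5 mol %), CH2Cl2, rt
Reagents that add atoms: propane-1,3-dithiol, SCCCS
Why: Lewis acid-catalysed dithioacetalisation turns the aldehyde carbon into an acyl-anion-type nucleophile precursor, and Zn(OTf)2 is mild enough to spare the silyl ethers and the benzylic C2–O bond of the dihydrobenzofuran.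

**Coupling and end game**

Step 24
Reactants: 29 2-(ArB)-1,3-dithiane, 30 (5R)-5-(Men-oxy)furan-2(5H)-one, 18 ArA–CH2Br
Product: 33 (3R,4R,5R)-3-(ArA-methyl)-4-[2-(ArB)-1,3-dithian-2-yl]-5-(Men-oxy)dihydrofuran-2(3H)-one, via 2-lithio-1,3-dithiane 31 (not isolated), via lithium lactone enolate 32 (not isolated)
Conditions: n-BuLi, THF, −78 °C; 30, −78 °C; then 18, DMPU, −78 to −20 °C
Reagents that add atoms: none
Why: n-BuLi removes the dithiane C2–H of 29, the soft aryl- and sulfur-stabilised anion 31 adds 1,4 to furanone 30, and the lithium enolate 32 so formed is C-benzylated in the same flask by bromide 18, which makes the C3–CH2 bond joining the two halves. The closest known reaction type is the tandem conjugate addition–enolate alkylation of 5-alkoxyfuran-2(5H)-ones with lithiated 2-aryl-1,3-dithianes and benzyl bromides, the standard entry to trans-dibenzylbutyrolactone lignans. No ring is closed: the lactone ring arrives intact with 30 and both aryl units are attached to it as exocyclic substituents. C4 is controlled by the acetal centre C5, the nucleophile entering anti to the menthyloxy group, and C3 is controlled by C4, the bromide approaching the enolate face anti to the bulky dithianyl substituent, so the trans,trans (3R,4R,5R) product maps onto (3R,4R) of the target. The step needs 1,4- over 1,2-addition, C- over O-alkylation and mono-alkylation; the first is secured by the delocalised dithianyl anion at −78 °C, the others by the activated benzylic bromide with two free ortho positions, by DMPU and by the hindered, less acidic α-H of the product.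

Step 25
Reactants: 33 (3R,4R,5R)-3-(ArA-methyl)-4-[2-(ArB)-1,3-dithian-2-yl]-5-(Men-oxy)dihydrofuran-2(3H)-one
Product: 34 (3R,4R,5R)-3-(ArA-methyl)-4-(ArB-methyl)-5-(Men-oxy)dihydrofuran-2(3H)-one
Conditions: Raney Ni (W-2), EtOH/THF, rt
Reagents that add atoms: none
Why: Raney Ni desulfurisation cleaves the two benzylic C–S bonds and turns the dithiane carbon into the benzylic CH2 at room temperature, conditions under which silyl ethers, the acetal and the benzylic C–O bonds should survive.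

Step 26
Reactants: 34 (3R,4R,5R)-3-(ArA-methyl)-4-(ArB-methyl)-5-(Men-oxy)dihydrofuran-2(3H)-one
Product: 37 (3R,4R)-3-{4-hydroxy-3-[(1S,2S)-1,3-bis(TBS-oxy)-1-(4-hydroxy-3-methoxyphenyl)propan-2-yl]-5-methoxybenzyl}-4-{[(2S,3R)-2-(4-hydroxy-3-methoxyphenyl)-3-[(TBS-oxy)methyl]-7-methoxy-2,3-dihydrobenzofuran-5-yl]methyl}dihydrofuran-2(3H)-one, via aldehyde acid 35 (not isolated), via hydroxy acid 36 (not isolated)
Conditions: NaBH4, KOH, EtOH/THF/H2O, 0 °C to rt; then 1 M HCl to pH 3, rt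
Reagents that add atoms: none
Why: Hydroxide opens the acyl-acetal lactone to the carboxylate and the aldehyde with loss of menthol, NaBH4 already present reduces the aldehyde at once (which guards C4 against enolisation), and acidification closes the γ-lactone so that the former acetal carbon becomes C5H2, while the three aryl silyl ethers are cleaved by hydroxide and the alkyl silyl ethers stay (any aryl silyl ether that survived would fall in step 27).

Step 27
Reactants: 37 tris(alkyl-O-TBS) ether of the target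
Product: 38 (3R,4R)-3-{4-hydroxy-3-[(1S,2S)-1,3-dihydroxy-1-(4-hydroxy-3-methoxyphenyl)propan-2-yl]-5-methoxybenzyl}-4-{[(2S,3R)-2-(4-hydroxy-3-methoxyphenyl)-3-(hydroxymethyl)-7-methoxy-2,3-dihydrobenzofuran-5-yl]methyl}dihydrofuran-2(3H)-one (CNP0186558.2)
Conditions: Bu4NF, AcOH, THF, rt
Reagents that add atoms: none
Why: Acetic acid-buffered fluoride desilylation removes the three remaining silyl ethers under near-neutral conditions, which avoids quinone methide formation and acid-induced cyclisation of the 4-hydroxybenzylic alcohol onto the neighbouring phenol.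

**Compound list**

1 | methyl vanillate | COC(=O)c1ccc(O)c(OC)c1 | starting material
2 | methyl 4-(allyloxy)-3-methoxybenzoate | COC(=O)c1ccc(OCC=C)c(OC)c1 | intermediate
3 | methyl 3-allyl-4-hydroxy-5-methoxybenzoate | COC(=O)c1cc(CC=C)c(O)c(OC)c1 | intermediate
4 | methyl 3-allyl-4-(benzyloxy)-5-methoxybenzoate | COC(=O)c1cc(CC=C)c(OCc2ccccc2)c(OC)c1 | intermediate
5 | methyl 4-(benzyloxy)-3-methoxy-5-(2-oxoethyl)benzoate | COC(=O)c1cc(CC=O)c(OCc2ccccc2)c(OC)c1 | intermediate
6 | 2-[2-(benzyloxy)-3-methoxy-5-(methoxycarbonyl)phenyl]acetic acid | COC(=O)c1cc(CC(=O)O)c(OCc2ccccc2)c(OC)c1 | intermediate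
7 | vanillin | COc1cc(C=O)ccc1O | starting material
8 | 4-(TBS-oxy)-3-methoxybenzaldehyde | COc1cc(C=O)ccc1O[Si](C)(C)C(C)(C)C | intermediate
9 | mixed anhydride of acid 6 with pivalic acid | COC(=O)c1cc(CC(=O)OC(=O)C(C)(C)C)c(OCc2ccccc2)c(OC)c1 | intermediate
10 | (S)-4-benzyloxazolidin-2-one | O=C1N[C@@H](Cc2ccccc2)CO1 | starting material
11 | (S)-4-benzyl-3-{[2-(benzyloxy)-3-methoxy-5-(methoxycarbonyl)phenyl]acetyl}oxazolidin-2-one | COC(=O)c1cc(CC(=O)N2[C@@H](Cc3ccccc3)COC2=O)c(OCc2ccccc2)c(OC)c1 | intermediate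
12 | O-trimethylsilyl ether of 13 | COc1cc([C@@H](O[Si](C)(C)C)[C@H](C(=O)N2[C@@H](Cc3ccccc3)COC2=O)c2cc(C(=O)OC)cc(OC)c2OCc2ccccc2)ccc1O[Si](C)(C)C(C)(C)C | intermediate (not isolated)
13 | (S)-4-benzyl-3-[(2R,3S)-2-[2-(benzyloxy)-3-methoxy-5-(methoxycarbonyl)phenyl]-3-hydroxy-3-G-propanoyl]oxazolidin-2-one | COc1cc([C@@H](O)[C@H](C(=O)N2[C@@H](Cc3ccccc3)COC2=O)c2cc(C(=O)OC)cc(OC)c2OCc2ccccc2)ccc1O[Si](C)(C)C(C)(C)C | intermediate
14 | methyl 4-(benzyloxy)-3-[(1S,2S)-1,3-dihydroxy-1-G-propan-2-yl]-5-methoxybenzoate | COc1cc([C@@H](O)[C@H](CO)c2cc(C(=O)OC)cc(OC)c2OCc2ccccc2)ccc1O[Si](C)(C)C(C)(C)C | intermediate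
15 | methyl 4-hydroxy-3-[(1S,2S)-1,3-dihydroxy-1-G-propan-2-yl]-5-methoxybenzoate | COc1cc([C@@H](O)[C@H](CO)c2cc(C(=O)OC)cc(OC)c2O)ccc1O[Si](C)(C)C(C)(C)C | intermediate
16 | methyl 4-(TBS-oxy)-3-[(1S,2S)-1,3-bis(TBS-oxy)-1-G-propan-2-yl]-5-methoxybenzoate | COc1cc([C@@H](O[Si](C)(C)C(C)(C)C)[C@H](CO[Si](C)(C)C(C)(C)C)c2cc(C(=O)OC)cc(OC)c2O[Si](C)(C)C(C)(C)C)ccc1O[Si](C)(C)C(C)(C)C | intermediate
17 | {4-(TBS-oxy)-3-[(1S,2S)-1,3-bis(TBS-oxy)-1-G-propan-2-yl]-5-methoxyphenyl}methanol | COc1cc([C@@H](O[Si](C)(C)C(C)(C)C)[C@H](CO[Si](C)(C)C(C)(C)C)c2cc(CO)cc(OC)c2O[Si](C)(C)C(C)(C)C)ccc1O[Si](C)(C)C(C)(C)C | intermediate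
18 | 4-(TBS-oxy)-3-[(1S,2S)-1,3-bis(TBS-oxy)-1-G-propan-2-yl]-5-methoxybenzyl bromide (fragment A) | COc1cc([C@@H](O[Si](C)(C)C(C)(C)C)[C@H](CO[Si](C)(C)C(C)(C)C)c2cc(CBr)cc(OC)c2O[Si](C)(C)C(C)(C)C)ccc1O[Si](C)(C)C(C)(C)C | intermediate
19 | (R)-4-benzyloxazolidin-2-one | O=C1N[C@H](Cc2ccccc2)CO1 | starting material
20 | (R)-4-benzyl-3-{[2-(benzyloxy)-3-methoxy-5-(methoxycarbonyl)phenyl]acetyl}oxazolidin-2-one | COC(=O)c1cc(CC(=O)N2[C@H](Cc3ccccc3)COC2=O)c(OCc2ccccc2)c(OC)c1 | intermediate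
21 | O-trimethylsilyl ether of 22 | COc1cc([C@H](O[Si](C)(C)C)[C@@H](C(=O)N2[C@H](Cc3ccccc3)COC2=O)c2cc(C(=O)OC)cc(OC)c2OCc2ccccc2)ccc1O[Si](C)(C)C(C)(C)C | intermediate (not isolated)
22 | (R)-4-benzyl-3-[(2S,3R)-2-[2-(benzyloxy)-3-methoxy-5-(methoxycarbonyl)phenyl]-3-hydroxy-3-G-propanoyl]oxazolidin-2-one | COc1cc([C@H](O)[C@@H](C(=O)N2[C@H](Cc3ccccc3)COC2=O)c2cc(C(=O)OC)cc(OC)c2OCc2ccccc2)ccc1O[Si](C)(C)C(C)(C)C | intermediate
23 | methyl 4-(benzyloxy)-3-[(1R,2R)-1,3-dihydroxy-1-G-propan-2-yl]-5-methoxybenzoate | COc1cc([C@H](O)[C@@H](CO)c2cc(C(=O)OC)cc(OC)c2OCc2ccccc2)ccc1O[Si](C)(C)C(C)(C)C | intermediate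
24 | methyl 4-hydroxy-3-[(1R,2R)-1,3-dihydroxy-1-G-propan-2-yl]-5-methoxybenzoate | COc1cc([C@H](O)[C@@H](CO)c2cc(C(=O)OC)cc(OC)c2O)ccc1O[Si](C)(C)C(C)(C)C | intermediate
25 | methyl (2S,3R)-2-G-3-(hydroxymethyl)-7-methoxy-2,3-dihydrobenzofuran-5-carboxylate | COC(=O)c1cc(OC)c2c(c1)[C@H](CO)[C@@H](c1ccc(O[Si](C)(C)C(C)(C)C)c(OC)c1)O2 | intermediate
26 | methyl (2S,3R)-2-G-3-[(TBS-oxy)methyl]-7-methoxy-2,3-dihydrobenzofuran-5-carboxylate | COC(=O)c1cc(OC)c2c(c1)[C@H](CO[Si](C)(C)C(C)(C)C)[C@@H](c1ccc(O[Si](C)(C)C(C)(C)C)c(OC)c1)O2 | intermediate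
27 | {(2S,3R)-2-G-3-[(TBS-oxy)methyl]-7-methoxy-2,3-dihydrobenzofuran-5-yl}methanol | OCc1cc(OC)c2c(c1)[C@H](CO[Si](C)(C)C(C)(C)C)[C@@H](c1ccc(O[Si](C)(C)C(C)(C)C)c(OC)c1)O2 | intermediate
28 | (2S,3R)-2-G-3-[(TBS-oxy)methyl]-7-methoxy-2,3-dihydrobenzofuran-5-carbaldehyde | O=Cc1cc(OC)c2c(c1)[C@H](CO[Si](C)(C)C(C)(C)C)[C@@H](c1ccc(O[Si](C)(C)C(C)(C)C)c(OC)c1)O2 | intermediate
29 | 2-{(2S,3R)-2-G-3-[(TBS-oxy)methyl]-7-methoxy-2,3-dihydrobenzofuran-5-yl}-1,3-dithiane (fragment B) | C1CSC(SC1)c1cc(OC)c2c(c1)[C@H](CO[Si](C)(C)C(C)(C)C)[C@@H](c1ccc(O[Si](C)(C)C(C)(C)C)c(OC)c1)O2 | intermediate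
30 | (5R)-5-{[(1R,2S,5R)-2-isopropyl-5-methylcyclohexyl]oxy}furan-2(5H)-one | O=C1C=C[C@H](O[C@@H]2C[C@H](C)CC[C@H]2C(C)C)O1 | starting material
31 | 2-lithio derivative of dithiane 29 | [Li]C1(SCCCS1)c1cc(OC)c2c(c1)[C@H](CO[Si](C)(C)C(C)(C)C)[C@@H](c1ccc(O[Si](C)(C)C(C)(C)C)c(OC)c1)O2 | intermediate (not isolated)
32 | lithium enolate of (4R,5R)-4-[2-(ArB)-1,3-dithian-2-yl]-5-(Men-oxy)dihydrofuran-2(3H)-one | [Li]OC1=C[C@@H](C2(SCCCS2)c2cc(OC)c3c(c2)[C@H](CO[Si](C)(C)C(C)(C)C)[C@@H](c2ccc(O[Si](C)(C)C(C)(C)C)c(OC)c2)O3)[C@H](O[C@@H]2C[C@H](C)CC[C@H]2C(C)C)O1 | intermediate (not isolated)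
33 | (3R,4R,5R)-3-(ArA-methyl)-4-[2-(ArB)-1,3-dithian-2-yl]-5-(Men-oxy)dihydrofuran-2(3H)-one | COc1cc([C@@H](O[Si](C)(C)C(C)(C)C)[C@H](CO[Si](C)(C)C(C)(C)C)c2cc(C[C@H]3C(=O)O[C@@H](O[C@@H]4C[C@H](C)CC[C@H]4C(C)C)[C@@H]3C3(SCCCS3)c3cc(OC)c4c(c3)[C@H](CO[Si](C)(C)C(C)(C)C)[C@@H](c3ccc(O[Si](C)(C)C(C)(C)C)c(OC)c3)O4)cc(OC)c2O[Si](C)(C)C(C)(C)C)ccc1O[Si](C)(C)C(C)(C)C | intermediate
34 | (3R,4R,5R)-3-(ArA-methyl)-4-(ArB-methyl)-5-(Men-oxy)dihydrofuran-2(3H)-one | COc1cc([C@@H](O[Si](C)(C)C(C)(C)C)[C@H](CO[Si](C)(C)C(C)(C)C)c2cc(C[C@H]3C(=O)O[C@@H](O[C@@H]4C[C@H](C)CC[C@H]4C(C)C)[C@@H]3Cc3cc(OC)c4c(c3)[C@H](CO[Si](C)(C)C(C)(C)C)[C@@H](c3ccc(O[Si](C)(C)C(C)(C)C)c(OC)c3)O4)cc(OC)c2O[Si](C)(C)C(C)(C)C)ccc1O[Si](C)(C)C(C)(C)C | intermediate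
35 | (2R,3R)-2,3-dibenzyl-4-oxobutanoic acid corresponding to 37 (open form, CHO at the former acetal carbon, phenols free) | COc1cc([C@@H](O[Si](C)(C)C(C)(C)C)[C@H](CO[Si](C)(C)C(C)(C)C)c2cc(C[C@@H](C(=O)O)[C@H](C=O)Cc3cc(OC)c4c(c3)[C@H](CO[Si](C)(C)C(C)(C)C)[C@@H](c3ccc(O)c(OC)c3)O4)cc(OC)c2O)ccc1O | intermediate (not isolated)
36 | (2R,3R)-2,3-dibenzyl-4-hydroxybutanoic acid corresponding to 37 (seco acid of the lactone) | COc1cc([C@@H](O[Si](C)(C)C(C)(C)C)[C@H](CO[Si](C)(C)C(C)(C)C)c2cc(C[C@@H](C(=O)O)[C@H](CO)Cc3cc(OC)c4c(c3)[C@H](CO[Si](C)(C)C(C)(C)C)[C@@H](c3ccc(O)c(OC)c3)O4)cc(OC)c2O)ccc1O | intermediate (not isolated)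
37 | (3R,4R)-3-{4-hydroxy-3-[(1S,2S)-1,3-bis(TBS-oxy)-1-(4-hydroxy-3-methoxyphenyl)propan-2-yl]-5-methoxybenzyl}-4-{[(2S,3R)-2-(4-hydroxy-3-methoxyphenyl)-3-[(TBS-oxy)methyl]-7-methoxy-2,3-dihydrobenzofuran-5-yl]methyl}dihydrofuran-2(3H)-one | COc1cc([C@@H](O[Si](C)(C)C(C)(C)C)[C@H](CO[Si](C)(C)C(C)(C)C)c2cc(C[C@H]3C(=O)OC[C@@H]3Cc3cc(OC)c4c(c3)[C@H](CO[Si](C)(C)C(C)(C)C)[C@@H](c3ccc(O)c(OC)c3)O4)cc(OC)c2O)ccc1O | intermediate
38 | CNP0186558.2, (3R,4R)-3-{4-hydroxy-3-[(1S,2S)-1,3-dihydroxy-1-(4-hydroxy-3-methoxyphenyl)propan-2-yl]-5-methoxybenzyl}-4-{[(2S,3R)-2-(4-hydroxy-3-methoxyphenyl)-3-(hydroxymethyl)-7-methoxy-2,3-dihydrobenzofuran-5-yl]methyl}dihydrofuran-2(3H)-one | COc1cc([C@@H](O)[C@H](CO)c2cc(C[C@H]3C(=O)OC[C@@H]3Cc3cc(OC)c4c(c3)[C@H](CO)[C@@H](c3ccc(O)c(OC)c3)O4)cc(OC)c2O)ccc1O | target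

**Step count and risks**

Total step count: 27 steps (both branches counted).

Longest linear sequence: 19 steps (1 → 6 → 9 → 20 → 29 → 33 → 38; steps 1–5, 7, 15–23, 24–27).

The three steps most likely to fail:

Step 24 (key coupling). What may go wrong: 1,2-addition or proton transfer when 31 meets 30, or sluggish C-benzylation of the crowded enolate 32 next to the quaternary dithianyl carbon, leading to protonated Michael adduct, O-alkylation or decomposition of bromide 18. Fallback: the two bond formations are uncoupled. Anion 31 (from 29) is added to 30 as before and the enolate is quenched with NH4Cl to give the Michael adduct (4R,5R)-4-[2-(ArB)-1,3-dithian-2-yl]-5-(Men-oxy)dihydrofuran-2(3H)-one F3. Raney Ni then removes the dithiane to give (4R,5R)-4-(ArB-methyl)-5-(Men-oxy)dihydrofuran-2(3H)-one F4. Its much less hindered lithium enolate (LiN(i-Pr)2, THF, −78 °C, DMPU) is benzylated with 18 anti to the C4 substituent. The fallback sets out from 29 and 30 and comes back to the route at 34.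

Step 26 (reductive excision of the menthyloxy acetal). What may go wrong: epimerisation at C4 through the transient aldehyde under hydroxide, incomplete opening of the hindered acetal, or base-induced quinone methide formation from the phenoxides. Fallback: the lactone is built without an acetal carbon. Alcohol 27 is converted (CBr4, PPh3) into the benzyl bromide ArB–CH2Br F5. F5 alkylates the sodium enolate (NaN(SiMe3)2, THF, −78 °C) of (R)-4-benzyl-3-(4-methoxy-4-oxobutanoyl)oxazolidin-2-one to give (R)-4-benzyl-3-[(2R)-2-(ArB-methyl)-4-methoxy-4-oxobutanoyl]oxazolidin-2-one F6. LiBH4 reduces the imide, and the alkoxide closes onto the methyl ester to give (4R)-4-(ArB-methyl)dihydrofuran-2(3H)-one F7. Its lithium enolate (LiN(i-Pr)2, DMPU) is benzylated with 18 trans to the C4 substituent to give the hexakis-TBS ether of the target F8, and Bu4NF/AcOH removes all six silyl groups. This fallback sets out from 27 (and uses 18) and comes back to the route at 38.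

Step 9 (and its mirror image, step 16). What may go wrong: poor anti/syn or facial selectivity, or retro-aldol equilibration of the acidic arylacetyl imide under the Mg conditions. For fragment B the carbinol configuration is irrelevant (step 19 is stereoconvergent), so the problem matters for fragment A. Fallback: the stereocontrol element is changed to a thiazolidinethione, whose non-chelated enolate shows the opposite facial preference and whose acyl group is cleaved by NaBH4. Acid 6 is coupled (EDC, DMAP) with (R)-4-benzyl-1,3-thiazolidine-2-thione to give (R)-4-benzyl-3-{[2-(benzyloxy)-3-methoxy-5-(methoxycarbonyl)phenyl]acetyl}-1,3-thiazolidine-2-thione F1. The MgBr2·OEt2-catalysed anti-aldol reaction with 8 (Et3N, TMSCl, EtOAc; dilute HCl work-up) should give (R)-4-benzyl-3-[(2R,3S)-2-[2-(benzyloxy)-3-methoxy-5-(methoxycarbonyl)phenyl]-3-hydroxy-3-G-propanoyl]-1,3-thiazolidine-2-thione F2. NaBH4 in THF/H2O then releases diol 14. This fallback sets out from 6 and comes back to the route at 14.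

**Further compounds**

F1 | step 9 | (R)-4-benzyl-3-{[2-(benzyloxy)-3-methoxy-5-(methoxycarbonyl)phenyl]acetyl}-1,3-thiazolidine-2-thione | COC(=O)c1cc(CC(=O)N2[C@H](Cc3ccccc3)CSC2=S)c(OCc2ccccc2)c(OC)c1
F2 | step 9 | (R)-4-benzyl-3-[(2R,3S)-2-[2-(benzyloxy)-3-methoxy-5-(methoxycarbonyl)phenyl]-3-hydroxy-3-G-propanoyl]-1,3-thiazolidine-2-thione | COc1cc([C@@H](O)[C@H](C(=O)N2[C@H](Cc3ccccc3)CSC2=S)c2cc(C(=O)OC)cc(OC)c2OCc2ccccc2)ccc1O[Si](C)(C)C(C)(C)C
F3 | step 24 | (4R,5R)-4-[2-(ArB)-1,3-dithian-2-yl]-5-(Men-oxy)dihydrofuran-2(3H)-one | O=C1C[C@@H](C2(SCCCS2)c2cc(OC)c3c(c2)[C@H](CO[Si](C)(C)C(C)(C)C)[C@@H](c2ccc(O[Si](C)(C)C(C)(C)C)c(OC)c2)O3)[C@H](O[C@@H]2C[C@H](C)CC[C@H]2C(C)C)O1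
F4 | step 24 | (4R,5R)-4-(ArB-methyl)-5-(Men-oxy)dihydrofuran-2(3H)-one | O=C1C[C@@H](Cc2cc(OC)c3c(c2)[C@H](CO[Si](C)(C)C(C)(C)C)[C@@H](c2ccc(O[Si](C)(C)C(C)(C)C)c(OC)c2)O3)[C@H](O[C@@H]2C[C@H](C)CC[C@H]2C(C)C)O1
F5 | step 26 | (2S,3R)-5-(bromomethyl)-2-G-3-[(TBS-oxy)methyl]-7-methoxy-2,3-dihydrobenzofuran (ArB–CH2Br) | BrCc1cc(OC)c2c(c1)[C@H](CO[Si](C)(C)C(C)(C)C)[C@@H](c1ccc(O[Si](C)(C)C(C)(C)C)c(OC)c1)O2
F6 | step 26 | (R)-4-benzyl-3-[(2R)-2-(ArB-methyl)-4-methoxy-4-oxobutanoyl]oxazolidin-2-one | O=C1OC[C@@H](Cc2ccccc2)N1C(=O)[C@@H](CC(=O)OC)Cc1cc(OC)c2c(c1)[C@H](CO[Si](C)(C)C(C)(C)C)[C@@H](c1ccc(O[Si](C)(C)C(C)(C)C)c(OC)c1)O2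
F7 | step 26 | (4R)-4-(ArB-methyl)dihydrofuran-2(3H)-one | O=C1C[C@H](CO1)Cc1cc(OC)c2c(c1)[C@H](CO[Si](C)(C)C(C)(C)C)[C@@H](c1ccc(O[Si](C)(C)C(C)(C)C)c(OC)c1)O2
F8 | step 26 | (3R,4R)-3-(ArA-methyl)-4-(ArB-methyl)dihydrofuran-2(3H)-one (hexakis-TBS ether of the target) | COc1cc([C@@H](O[Si](C)(C)C(C)(C)C)[C@H](CO[Si](C)(C)C(C)(C)C)c2cc(C[C@H]3C(=O)OC[C@@H]3Cc3cc(OC)c4c(c3)[C@H](CO[Si](C)(C)C(C)(C)C)[C@@H](c3ccc(O[Si](C)(C)C(C)(C)C)c(OC)c3)O4)cc(OC)c2O[Si](C)(C)C(C)(C)C)ccc1O[Si](C)(C)C(C)(C)C
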